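**Plan**

1. Locants: C1 is the quaternary C–Me fusion carbon; C2 (O), C3, C4 (OH, i-Pr) and C5 (fusion CH) finish the five-membered ring; C6 (O), C7, C8(Me)=C9 and C10 finish the seven-membered ring. β is the face of the C2 oxygen and H5, α the face of the C1 methyl.
2. Cuts, in retrosynthetic order: the two angelate acyl C–O bonds; C8–CH3 (from CO2Me); C4–i-Pr (from a C4 ketone, carried earlier as a dioxolane); C5–H/C6–O (from C5=C6); then C1–C10 and C7–C8 of the seven-membered ring.
3. Enabling feature: the skipped diene C5=C6–C7–C8=C9 with C10 bonded to quaternary C1 is the signature of a cis-divinylcyclopropane Cope rearrangement. Ring C5–C6–C7–C8–C9–C10–C1 can therefore be grown on a 2-methyl-1-vinylcyclopentene (C7, C6, C5, C1) with a vinylcarbenoid (C8, C9, C10).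
4. Forward order: five-membered ring from 3-methylcyclopentenone (C2 oxygen, C4 ketal, C5 vinyl); seven-membered ring by cyclopropanation/Cope; then C5/C6 hydroboration, C4 carbinol, ester to methyl, and the two angelates last.
5. Stereochemistry: C2 by lipase resolution; C1 by the chiral dirhodium catalyst through the stereospecific boat Cope step (C4 is kept achiral so that nothing beside the vinyl group competes with the catalyst); C5 and C6 by syn hydroboration anti to the angular methyl; C4 by organocerium addition on the β face; both Z alkenes from angelic acid.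

Key step: step 11

Assumption: the prolinate catalyst is taken to follow its usual sense of induction with monosubstituted alkenes (the S catalyst giving the (1R,2S) cyclopropane from styrene and an aryldiazoacetate), which makes Rh2(S-DOSP)4, dirhodium tetrakis[(S)-N-(4-dodecylphenylsulfonyl)prolinate], the matching enantiomer; were the sense reversed, the R catalyst would be used in the same way.
Assumption: in steps 18 and 19 the less hindered C6 oxygen is taken to react before the neopentyl C2 oxygen.

**Route**

Step 1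
Reactants: 1 3-methylcyclopent-2-en-1-one
Product: 2 (±)-4-bromo-3-methylcyclopent-2-en-1-one
Conditions: NBS, AIBN (cat.), CCl4, reflux
Reagents that add atoms: N-bromosuccinimide, O=C1CCC(=O)N1Br
Why: Wohl–Ziegler allylic bromination; hydrogen abstraction at the ring γ-CH2 gives the secondary, carbonyl-conjugated radical, which should be brominated in preference to the primary radical at the methyl group.

Step 2
Reactants: 2 (±)-4-bromo-3-methylcyclopent-2-en-1-one
Product: 3 (±)-4-hydroxy-3-methylcyclopent-2-en-1-one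
Conditions: Ag2CO3, acetone/H2O, rt, dark
Reagents that add atoms: water, O
Why: silver-assisted solvolysis of the allylic bromide by water under near-neutral conditions, which spares the base-sensitive γ-hydroxy enone; the product is racemic.

Step 3
Reactants: 3 (±)-4-hydroxy-3-methylcyclopent-2-en-1-one
Product: 4 (S)-4-hydroxy-3-methylcyclopent-2-en-1-one
Conditions: Burkholderia cepacia lipase (Amano PS), vinyl acetate, MTBE, 30 °C, stopped just past half conversion
Reagents that add atoms: none
Why: enzymatic kinetic resolution by enantioselective transesterification; by Kazlauskas' rule and the behaviour of the closely related 4-hydroxycyclopentenones, the R alcohol should be acetylated and the S alcohol, which carries the future C2 configuration, recovered.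

Step 4
Reactants: 4 (S)-4-hydroxy-3-methylcyclopent-2-en-1-one
Product: 5 (S)-4-(tert-butyldimethylsilyloxy)-3-methylcyclopent-2-en-1-one
Conditions: TBSCl, imidazole, DMF, 0 °C → rt
Reagents that add atoms: tert-butyldimethylsilyl chloride, CC(C)(C)[Si](C)(C)Cl
Why: standard silylation of a secondary alcohol; the stereocentre is untouched and the silyl ether lasts until step 18.

Step 5
Reactants: 5 (S)-4-(tert-butyldimethylsilyloxy)-3-methylcyclopent-2-en-1-one
Product: 6 (S)-4-(tert-butyldimethylsilyloxy)-2-iodo-3-methylcyclopent-2-en-1-one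
Conditions: I2, pyridine, CH2Cl2, rt
Reagents that add atoms: iodine, II
Why: Johnson α-iodination of an enone (reversible conjugate addition of pyridine, iodination of the enolate, loss of pyridine), known for β-methyl cycloalkenones although slower than for the unsubstituted parent.

Step 6
Reactants: 6 (S)-4-(tert-butyldimethylsilyloxy)-2-iodo-3-methylcyclopent-2-en-1-one
Product: 7 (S)-8-(tert-butyldimethylsilyloxy)-6-iodo-7-methyl-1,4-dioxaspiro[4.4]non-6-ene
Conditions: (Me3SiOCH2)2, TMSOTf (cat.), CH2Cl2, −78 → −20 °C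
Reagents that add atoms: 1,2-bis(trimethylsilyloxy)ethane, C[Si](C)(C)OCCO[Si](C)(C)C
Why: Noyori ketalisation under aprotic conditions that keep the silyl ether; the α-iodine holds the alkene in place, and C4 now bears two identical oxygens.

Step 7
Reactants: 7 (S)-8-(tert-butyldimethylsilyloxy)-6-iodo-7-methyl-1,4-dioxaspiro[4.4]non-6-ene; 8 tributyl(vinyl)stannane
Product: 9 (S)-8-(tert-butyldimethylsilyloxy)-7-methyl-6-vinyl-1,4-dioxaspiro[4.4]non-6-ene
Conditions: Pd(PPh3)4 (5 mol %), CuI, CsF, DMF, 45 °C
Reagents that add atoms: tributyl(vinyl)stannane (8), C=C[Sn](CCCC)(CCCC)CCCC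
Why: Stille coupling of a 2-iodocycloalkenone ketal, a standard substrate class; copper iodide and fluoride accelerate transmetalation at the hindered tetrasubstituted alkenyl iodide.

Step 8
Reactants: 10 methyl acetoacetate
Product: 11 methyl 2-diazo-3-oxobutanoate
Conditions: 4-acetamidobenzenesulfonyl azide, Et3N, MeCN, 0 °C → rt
Reagents that add atoms: 4-acetamidobenzenesulfonyl azide, CC(=O)Nc1ccc(cc1)S(=O)(=O)N=[N+]=[N-]
Why: Regitz diazo transfer to the activated methylene of a β-keto ester.

Step 9
Reactants: 11 methyl 2-diazo-3-oxobutanoate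
Product: 12 (±)-methyl 2-diazo-3-hydroxybutanoate
Conditions: NaBH4, MeOH, 0 °C
Reagents that add atoms: none
Why: borohydride reduces the ketone and leaves the diazo ester intact; the carbinol stereocentre is lost in the next step.

Step 10
Reactants: 12 (±)-methyl 2-diazo-3-hydroxybutanoate
Product: 13 methyl 2-diazobut-3-enoate
Conditions: POCl3, Et3N, CH2Cl2, 0 °C
Reagents that add atoms: none
Why: dehydration through the dichlorophosphate, the established route to this vinyldiazoacetate, which is kept cold in pentane and used at once because it cyclises to a pyrazole on standing.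

Step 11
Reactants: 9 (S)-8-(tert-butyldimethylsilyloxy)-7-methyl-6-vinyl-1,4-dioxaspiro[4.4]non-6-ene; 13 methyl 2-diazobut-3-enoate
Product: 15 methyl 2β-(tert-butyldimethylsilyloxy)-4,4-(ethylenedioxy)-1α-methylbicyclo[5.3.0]deca-5,8-diene-8-carboxylate (plan locants; C5=C6 and C8=C9), via cis-divinylcyclopropane 14 (not isolated)
Conditions: Rh2(S-DOSP)4 (2 mol %), 13 (3 equiv, cold pentane solution) added slowly, hexanes, −40 °C → rt; then toluene, 80 °C
Reagents that add atoms: methyl 2-diazobut-3-enoate (13), C=CC(=[N+]=[N-])C(=O)OC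
Why: Loss of dinitrogen from 13 at the dirhodium catalyst gives a donor/acceptor vinylcarbenoid that cyclopropanates the only accessible alkene of 9, the monosubstituted vinyl group (C6=C7), forming C7–C8 and, transiently, C6–C8 with the vinyl and cyclopentenyl groups cis (14). The cis-divinylcyclopropane then undergoes a strain-driven [3,3] shift through the obligatory boat transition state, breaking C6–C8 and forming C1–C10, so that ring C5–C6–C7–C8–C9–C10–C1 is closed by a sigmatropic annulation onto the cyclopentene, in sum a formal (4+3) cycloaddition. The closest known reaction type is the dirhodium-catalysed vinyldiazoacetate/diene tandem cyclopropanation–Cope rearrangement, which is documented for 1-vinylcycloalkenes whose tetrasubstituted terminus becomes a quaternary ring-fusion carbon. The only new stereocentre, C1, is fixed by the cyclopropane configuration, which the prolinate catalyst sets on the prochiral vinyl group and the stereospecific boat step hands on; the (1S,2S)-cyclopropane places C10 on the β face, syn to the C2 silyloxy group. Site selectivity (vinyl versus tetrasubstituted ring alkene) follows from the steric demand of donor/acceptor carbenoids, cis selectivity from their usual preference, and facial selectivity from the catalyst alone, because the C4 dioxolane shows the same group to both faces and the C2 stereocentre is remote. The inward C1 methyl retards the Cope step, hence the warming period.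

Step 12
Reactants: 15 diene ester
Product: 17 methyl 2β-(tert-butyldimethylsilyloxy)-4,4-(ethylenedioxy)-6β-hydroxy-1α-methyl-5βH-bicyclo[5.3.0]dec-8-ene-8-carboxylate, via C6 alkylborane 16 (not isolated)
Conditions: BH3·THF, THF, 0 °C → rt; then NaOH, H2O2, 0 °C
Reagents that add atoms: hydrogen peroxide, OO
Why: hydroboration–oxidation; the electron-rich C5=C6 alkene reacts while the conjugated ester alkene is inert, boron goes to the less substituted C6, and syn delivery of H and B on the β face, opposite the angular C1 methyl (the selectivity known from Δ5-steroids beside an angular methyl), should set H5 β and O6 β (trans fusion), with retention in the oxidation.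

Step 13
Reactants: 17 C6 alcohol
Product: 18 methyl 2β,6β-bis(tert-butyldimethylsilyloxy)-4,4-(ethylenedioxy)-1α-methyl-5βH-bicyclo[5.3.0]dec-8-ene-8-carboxylate
Conditions: TBSOTf, 2,6-lutidine, CH2Cl2, −78 → 0 °C
Reagents that add atoms: tert-butyldimethylsilyl trifluoromethanesulfonate, CC(C)(C)[Si](C)(C)OS(=O)(=O)C(F)(F)F
Why: silyl triflate silylation of a hindered secondary alcohol, fast enough at low temperature to leave the dioxolane alone; C2 and C6 now carry the same group and can be freed together.

Step 14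
Reactants: 18 bis-silyl ether ketal
Product: 19 methyl 2β,6β-bis(tert-butyldimethylsilyloxy)-1α-methyl-4-oxo-5βH-bicyclo[5.3.0]dec-8-ene-8-carboxylate
Conditions: PPTS, acetone/H2O, 50 °C
Reagents that add atoms: water, O
Why: buffered acid-catalysed ketal hydrolysis, mild enough to keep both secondary silyl ethers and to avoid enolisation of the new ketone toward C5 (epimerisation) or loss of the β-silyloxy groups.

Step 15
Reactants: 19 C4 ketone; 20 isopropylmagnesium chloride
Product: 21 methyl 2β,6β-bis(tert-butyldimethylsilyloxy)-4α-hydroxy-4β-isopropyl-1α-methyl-5βH-bicyclo[5.3.0]dec-8-ene-8-carboxylate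
Conditions: CeCl3 (anhydrous), i-PrMgCl, THF, −78 °C
Reagents that add atoms: isopropylmagnesium chloride (20), CC(C)[Mg]Cl
Why: organocerium 1,2-addition (Imamoto conditions), chosen because the weakly basic reagent adds to hindered, enolisable ketones without β-hydride reduction and ignores the conjugated ester at −78 °C; attack along the equatorial β trajectory, syn to H5 and away from the C1 methyl that is 1,3-diaxial to the α approach, should place isopropyl β and hydroxyl α.

Step 16
Reactants: 21 tertiary alcohol ester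
Product: 22 2β,6β-bis(tert-butyldimethylsilyloxy)-8-(hydroxymethyl)-4β-isopropyl-1α-methyl-5βH-bicyclo[5.3.0]dec-8-en-4α-ol
Conditions: i-Bu2AlH (4 equiv), CH2Cl2, −78 → 0 °C; aq. potassium sodium tartrate
Reagents that add atoms: none
Why: 1,2-reduction of the α,β-unsaturated ester to the primary allylic alcohol by diisobutylaluminium hydride; silyl ethers and the alkene are untouched and the tertiary hydroxyl only consumes one equivalent.

Step 17
Reactants: 22 allylic alcohol
Product: 24 2β,6β-bis(tert-butyldimethylsilyloxy)-4β-isopropyl-1α,8-dimethyl-5βH-bicyclo[5.3.0]dec-8-en-4α-ol, via allylic mesylate 23 (not isolated)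
Conditions: MsCl, Et3N, THF, −30 °C; then LiBHEt3, −30 → 0 °C
Reagents that add atoms: none
Why: selective sulfonylation of the primary allylic alcohol (the tertiary C4 hydroxyl does not react) followed by direct SN2 hydride displacement with lithium triethylborohydride, which at a primary allylic carbon should outrun SN2′ attack at the ring carbon and leave C8=C9 in place.

Step 18
Reactants: 24 bis-silyl ether
Product: 26 4β-isopropyl-1α,8-dimethyl-5βH-bicyclo[5.3.0]dec-8-ene-2β,4α,6β-triol, via 6-hydroxy 2-silyl ether 25 (not isolated)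
Conditions: TBAF, THF, 50 °C
Reagents that add atoms: none
Why: fluoride-induced cleavage of both secondary silyl ethers under basic conditions that cannot dehydrate the tertiary alcohol or move the trisubstituted alkene.

Step 19
Reactants: 26 triol; 27 angelic acid
Product: 29 CNP0303897.1 (2β,6β-bis(angeloyloxy)-4β-isopropyl-1α,8-dimethyl-5βH-bicyclo[5.3.0]dec-8-en-4α-ol), via 6-monoangelate 28 (not isolated)
Conditions: angelic acid, 2,4,6-trichlorobenzoyl chloride, Et3N, toluene, rt; then 26, 80 °C
Reagents that add atoms: angelic acid (27), C/C=C(/C)C(=O)O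
Why: Yamaguchi-type mixed-anhydride esterification without DMAP, the standard way to acylate hindered secondary alcohols with angelic acid without Z-to-E isomerisation; the alcohols attack the unhindered angeloyl carbonyl and the tertiary C4 hydroxyl stays free.

**Compound list**

1 | 3-methylcyclopent-2-en-1-one | CC1=CC(=O)CC1 | starting material
2 | (±)-4-bromo-3-methylcyclopent-2-en-1-one | CC1=CC(=O)CC1Br | intermediate
3 | (±)-4-hydroxy-3-methylcyclopent-2-en-1-one | CC1=CC(=O)CC1O | intermediate
4 | (S)-4-hydroxy-3-methylcyclopent-2-en-1-one | CC1=CC(=O)C[C@@H]1O | intermediate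
5 | (S)-4-(tert-butyldimethylsilyloxy)-3-methylcyclopent-2-en-1-one | CC1=CC(=O)C[C@@H]1O[Si](C)(C)C(C)(C)C | intermediate
6 | (S)-4-(tert-butyldimethylsilyloxy)-2-iodo-3-methylcyclopent-2-en-1-one | CC1=C(I)C(=O)C[C@@H]1O[Si](C)(C)C(C)(C)C | intermediate
7 | (S)-8-(tert-butyldimethylsilyloxy)-6-iodo-7-methyl-1,4-dioxaspiro[4.4]non-6-ene | CC1=C(I)C2(OCCO2)C[C@@H]1O[Si](C)(C)C(C)(C)C | intermediate
8 | tributyl(vinyl)stannane | C=C[Sn](CCCC)(CCCC)CCCC | starting material
9 | (S)-8-(tert-butyldimethylsilyloxy)-7-methyl-6-vinyl-1,4-dioxaspiro[4.4]non-6-ene (diene; C4 as dioxolane, C2 as TBS ether) | C=CC1=C(C)[C@@H](O[Si](C)(C)C(C)(C)C)CC12OCCO2 | intermediate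
10 | methyl acetoacetate | COC(=O)CC(C)=O | starting material
11 | methyl 2-diazo-3-oxobutanoate | COC(=O)C(=[N+]=[N-])C(C)=O | intermediate
12 | (±)-methyl 2-diazo-3-hydroxybutanoate | COC(=O)C(=[N+]=[N-])C(C)O | intermediate
13 | methyl 2-diazobut-3-enoate | C=CC(=[N+]=[N-])C(=O)OC | intermediate
14 | methyl (1S,2S)-2-[(8S)-8-(tert-butyldimethylsilyloxy)-7-methyl-1,4-dioxaspiro[4.4]non-6-en-6-yl]-1-vinylcyclopropane-1-carboxylate (cis-divinylcyclopropane) | COC(=O)[C@]1(C=C)C[C@H]1C2=C(C)[C@@H](O[Si](C)(C)C(C)(C)C)CC23OCCO3 | intermediate (not isolated)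
15 | methyl 2β-(tert-butyldimethylsilyloxy)-4,4-(ethylenedioxy)-1α-methylbicyclo[5.3.0]deca-5,8-diene-8-carboxylate (plan locants) | COC(=O)C1=CC[C@@]2(C)[C@@H](O[Si](C)(C)C(C)(C)C)CC3(OCCO3)C2=CC1 | intermediate
16 | C6β-borane adduct of 15 (5βH, monoalkylborane) | B[C@H]1CC(C(=O)OC)=CC[C@@]2(C)[C@@H](O[Si](C)(C)C(C)(C)C)CC3(OCCO3)[C@H]12 | intermediate (not isolated)
17 | methyl 2β-(tert-butyldimethylsilyloxy)-4,4-(ethylenedioxy)-6β-hydroxy-1α-methyl-5βH-bicyclo[5.3.0]dec-8-ene-8-carboxylate | O[C@H]1CC(C(=O)OC)=CC[C@@]2(C)[C@@H](O[Si](C)(C)C(C)(C)C)CC3(OCCO3)[C@H]12 | intermediate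
18 | methyl 2β,6β-bis(tert-butyldimethylsilyloxy)-4,4-(ethylenedioxy)-1α-methyl-5βH-bicyclo[5.3.0]dec-8-ene-8-carboxylate | CC(C)(C)[Si](C)(C)O[C@H]1CC(C(=O)OC)=CC[C@@]2(C)[C@@H](O[Si](C)(C)C(C)(C)C)CC3(OCCO3)[C@H]12 | intermediate
19 | methyl 2β,6β-bis(tert-butyldimethylsilyloxy)-1α-methyl-4-oxo-5βH-bicyclo[5.3.0]dec-8-ene-8-carboxylate | CC(C)(C)[Si](C)(C)O[C@H]1CC(C(=O)OC)=CC[C@@]2(C)[C@@H](O[Si](C)(C)C(C)(C)C)CC(=O)[C@H]12 | intermediate
20 | isopropylmagnesium chloride | CC(C)[Mg]Cl | starting material
21 | methyl 2β,6β-bis(tert-butyldimethylsilyloxy)-4α-hydroxy-4β-isopropyl-1α-methyl-5βH-bicyclo[5.3.0]dec-8-ene-8-carboxylate | CC(C)(C)[Si](C)(C)O[C@H]1CC(C(=O)OC)=CC[C@@]2(C)[C@@H](O[Si](C)(C)C(C)(C)C)C[C@@](O)(C(C)C)[C@H]12 | intermediate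
22 | 2β,6β-bis(tert-butyldimethylsilyloxy)-8-(hydroxymethyl)-4β-isopropyl-1α-methyl-5βH-bicyclo[5.3.0]dec-8-en-4α-ol | CC(C)(C)[Si](C)(C)O[C@H]1CC(CO)=CC[C@@]2(C)[C@@H](O[Si](C)(C)C(C)(C)C)C[C@@](O)(C(C)C)[C@H]12 | intermediate
23 | primary allylic methanesulfonate of 22 | CC(C)(C)[Si](C)(C)O[C@H]1CC(COS(C)(=O)=O)=CC[C@@]2(C)[C@@H](O[Si](C)(C)C(C)(C)C)C[C@@](O)(C(C)C)[C@H]12 | intermediate (not isolated)
24 | 2β,6β-bis(tert-butyldimethylsilyloxy)-4β-isopropyl-1α,8-dimethyl-5βH-bicyclo[5.3.0]dec-8-en-4α-ol | CC(C)(C)[Si](C)(C)O[C@H]1CC(C)=CC[C@@]2(C)[C@@H](O[Si](C)(C)C(C)(C)C)C[C@@](O)(C(C)C)[C@H]12 | intermediate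
25 | 2β-(tert-butyldimethylsilyloxy)-4β-isopropyl-1α,8-dimethyl-5βH-bicyclo[5.3.0]dec-8-ene-4α,6β-diol | O[C@H]1CC(C)=CC[C@@]2(C)[C@@H](O[Si](C)(C)C(C)(C)C)C[C@@](O)(C(C)C)[C@H]12 | intermediate (not isolated)
26 | 4β-isopropyl-1α,8-dimethyl-5βH-bicyclo[5.3.0]dec-8-ene-2β,4α,6β-triol | O[C@H]1CC(C)=CC[C@@]2(C)[C@@H](O)C[C@@](O)(C(C)C)[C@H]12 | intermediate
27 | angelic acid, (Z)-2-methylbut-2-enoic acid | C/C=C(/C)C(=O)O | starting material
28 | 6β-angeloyloxy-4β-isopropyl-1α,8-dimethyl-5βH-bicyclo[5.3.0]dec-8-ene-2β,4α-diol | C/C=C(/C)C(=O)O[C@H]1CC(C)=CC[C@@]2(C)[C@@H](O)C[C@@](O)(C(C)C)[C@H]12 | intermediate (not isolated)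
29 | CNP0303897.1, 2β,6β-bis(angeloyloxy)-4β-isopropyl-1α,8-dimethyl-5βH-bicyclo[5.3.0]dec-8-en-4α-ol | C/C=C(/C)C(=O)O[C@H]1CC(C)=CC[C@@]2(C)[C@@H](OC(=O)/C(C)=C\C)C[C@@](O)(C(C)C)[C@H]12 | target

**Step count**

Total: 19 steps. Longest linear sequence: 16 steps (steps 1–7 and 11–19); the three-step branch to 13 (steps 8–10) joins at step 11.

**Steps most likely to fail**

Step 11. The unsubstituted vinyldiazo ester may decay (cyclisation to the pyrazole, carbene dimerisation, reaction through its vinyl terminus) faster than it cyclopropanates a hindered diene. The Cope shift past the inward methyl may also stall, or facial control by the catalyst may be incomplete. The fallback sets out from 11 and 9 and comes back at 15. Diazo ketoester 11 would be silylated (TBSOTf, Et3N, CH2Cl2, 0 °C) to methyl 3-(tert-butyldimethylsilyloxy)-2-diazobut-3-enoate F1, a storable vinyldiazo ester and the usual partner for hindered dienes. With 9 and Rh2(S-PTAD)4 in hexanes it should give, by the same cyclopropanation–Cope sequence, the C9 silyl enol ether of the bicyclic keto ester F2. Buffered fluoride (TBAF, AcOH, THF, −20 °C) would free the β-keto ester F3 without touching the secondary silyl ether. NaBH4 in MeOH would give the β-hydroxy ester F4, and mesylation to the mesylate F5 followed by DBU would eliminate toward the ester to give 15.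

Step 15. The hindered ketone, which has a silyloxy group β on each side, may be enolised (with epimerisation at C5 or loss of silanolate) or reduced instead of alkylated, or the isopropyl group may enter from the α face. The fallback sets out from 19 and comes back at 22; it makes the C4–O bond by oxidation of an alkene instead of the C4–C bond by carbonyl addition. KN(SiMe3)2 and PhNTf2 (THF, −78 °C) would deprotonate the C3 methylene rather than the congested C5 methine and give the C3=C4 enol triflate F6. Iron-catalysed Kumada coupling (i-PrMgCl, Fe(acac)3, THF/NMP, −30 °C) would give the 4-isopropyl C3=C4 alkene F7. mCPBA (NaHCO3, CH2Cl2, 0 °C) should epoxidise this electron-rich alkene, not the enoate, on the α face anti to the allylic C2 silyl ether, giving the α-epoxide F8. LiAlH4 (Et2O, 0 °C) would then deliver hydride to the secondary C3 terminus of the epoxide and reduce the ester, leaving the tertiary 4α-alcohol and the primary allylic alcohol of 22.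

Step 19. Forcing bis-acylation of two hindered secondary alcohols may stop at a monoester or be accompanied by Z-to-E isomerisation to tiglates. The fallback sets out from 26 and comes back at 29; it builds the Z alkenes on the esters instead of transferring them. Triol 26 would be esterified at both secondary hydroxyls with 2-[bis(2,2,2-trifluoroethoxy)phosphoryl]propanoic acid (DCC, DMAP, CH2Cl2) to the 2β,6β-bis(phosphonopropionate) F9. Double Still–Gennari olefination with acetaldehyde (KN(SiMe3)2, 18-crown-6, THF, −78 °C) should then form both (Z)-2-methylbut-2-enoates and give 29.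

**Further compounds**

F1 | step 11 | methyl 3-(tert-butyldimethylsilyloxy)-2-diazobut-3-enoate | C=C(O[Si](C)(C)C(C)(C)C)C(=[N+]=[N-])C(=O)OC
F2 | step 11 | methyl 2β,9-bis(tert-butyldimethylsilyloxy)-4,4-(ethylenedioxy)-1α-methylbicyclo[5.3.0]deca-5,8-diene-8-carboxylate | COC(=O)C1=C(O[Si](C)(C)C(C)(C)C)C[C@@]2(C)[C@@H](O[Si](C)(C)C(C)(C)C)CC3(OCCO3)C2=CC1
F3 | step 11 | methyl 2β-(tert-butyldimethylsilyloxy)-4,4-(ethylenedioxy)-1α-methyl-9-oxobicyclo[5.3.0]dec-5-ene-8-carboxylate (C8 epimers) | COC(=O)C1C(=O)C[C@@]2(C)[C@@H](O[Si](C)(C)C(C)(C)C)CC3(OCCO3)C2=CC1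
F4 | step 11 | methyl 2β-(tert-butyldimethylsilyloxy)-4,4-(ethylenedioxy)-9-hydroxy-1α-methylbicyclo[5.3.0]dec-5-ene-8-carboxylate (C8/C9 diastereomers) | COC(=O)C1C(O)C[C@@]2(C)[C@@H](O[Si](C)(C)C(C)(C)C)CC3(OCCO3)C2=CC1
F5 | step 11 | C9 methanesulfonate of F4 | COC(=O)C1C(OS(C)(=O)=O)C[C@@]2(C)[C@@H](O[Si](C)(C)C(C)(C)C)CC3(OCCO3)C2=CC1
F6 | step 15 | methyl 2β,6β-bis(tert-butyldimethylsilyloxy)-1α-methyl-4-(trifluoromethylsulfonyloxy)-5βH-bicyclo[5.3.0]deca-3,8-diene-8-carboxylate | CC(C)(C)[Si](C)(C)O[C@H]1CC(C(=O)OC)=CC[C@@]2(C)[C@@H](O[Si](C)(C)C(C)(C)C)C=C(OS(=O)(=O)C(F)(F)F)[C@H]12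
F7 | step 15 | methyl 2β,6β-bis(tert-butyldimethylsilyloxy)-4-isopropyl-1α-methyl-5βH-bicyclo[5.3.0]deca-3,8-diene-8-carboxylate | CC(C)(C)[Si](C)(C)O[C@H]1CC(C(=O)OC)=CC[C@@]2(C)[C@@H](O[Si](C)(C)C(C)(C)C)C=C(C(C)C)[C@H]12
F8 | step 15 | methyl 2β,6β-bis(tert-butyldimethylsilyloxy)-3α,4α-epoxy-4β-isopropyl-1α-methyl-5βH-bicyclo[5.3.0]dec-8-ene-8-carboxylate | CC(C)(C)[Si](C)(C)O[C@H]1CC(C(=O)OC)=CC[C@@]2(C)[C@@H](O[Si](C)(C)C(C)(C)C)[C@@H]3O[C@]3(C(C)C)[C@H]12
F9 | step 19 | 2β,6β-bis{2-[bis(2,2,2-trifluoroethoxy)phosphoryl]propanoyloxy}-4β-isopropyl-1α,8-dimethyl-5βH-bicyclo[5.3.0]dec-8-en-4α-ol | CC(C(=O)O[C@H]1CC(C)=CC[C@@]2(C)[C@@H](OC(=O)C(C)P(=O)(OCC(F)(F)F)OCC(F)(F)F)C[C@@](O)(C(C)C)[C@H]12)P(=O)(OCC(F)(F)F)OCC(F)(F)F
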